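Before starting material is spent on recipe winter or recipe autumn, a reckoning on paper can compare them by asking what remains of the coupling partner once the protic impurity has taken its share.

| flask | starting material | coupling partner | protic impurity | free catalyst | remark | time |
|---|---|---|---|---|---|---|
| violet | 1.5 M | 0.89 equiv | 0.15 M | 0.23 mol% | run made earlier |  |
| green | 1.5 M | 1.3 equiv | 0.15 M | 0.23 mol% | run made earlier |  |
| grey | 1.5 M | 1.9 equiv | 0.15 M | 0.23 mol% | run made earlier |  |
| blue | 1.5 M | 2 equiv | 0.38 M | 0.23 mol% | run made earlier |  |
| winter | 1.5 M | 2.00 equiv | 0.150 M | 0.23 mol% |  | 12 min |
| autumn | 1.5 M | 1.00 equiv | 0.500 M | 0.23 mol% |  | 12 min |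

| violet: time / min | violet: product / % | green: time / min | green: product / % | grey: time / min | grey: product / % | blue: time / min | blue: product / % |
|---|---|---|---|---|---|---|---|
| 1.50 | 19 | 1.50 | 28 | 1.50 | 39 | 0.833 | 23 |
| 3.00 | 37 | 3.00 | 52 | 3.00 | 66 | 2.00 | 48 |
| 5.00 | 50 | 5.00 | 65 | 5.00 | 84 | 4.00 | 75 |
| 6.00 | 54 | 6.00 | 71 | 6.00 | 92 | 6.00 | 91 |
| 8.00 | 60 | 8.00 | 83 | 8.00 | 96 | 8.00 | 91 |

(scatter of a reading: 2 percentage points)

- what was read earlier has a scatter of 2 percentage points, one standard deviation

1. which one finishes higher in amount of product, in percent of the starting material charged ("neither" within 2 percentage points) (winter / autumn / neither)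
2. amount of product at the end, in percent of the starting material charged, winter
3. amount of product at the end, in percent of the starting material charged, autumn

The bench rule says that product follows the limiting reagent, read from the equivalents weighed in. Applied honestly, it makes starting material limiting in both recipes, with 2.00 equiv of coupling partner in winter and 1.00 equiv in autumn, so it promises full conversion in each and cannot separate them.

Suppose each protic impurity destroys one coupling partner. The rule then stops working where the ratio c(protic impurity)/c(starting material) exceeds the excess of partner. In winter that ratio is 0.100 against an excess of 1.00, so the rule stands. In autumn it is 0.333 against 0, so the rule fails.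

Autumn keeps 0.667 and winter 1.90. This is the net partner, the equivalents of coupling partner minus that ratio. Below one it caps product at 66.7% for autumn, while winter is capped by its starting material at 100%.

A cap is approached from below. Violet, with net partner 0.790, read 60% at 8.00 min and was still climbing, while grey read 96%. My own reckoning therefore puts winter close to its cap and autumn somewhat under its own at 12 min.

The forecast chose winter, with 96% for winter and 62% for autumn, holding that the “impurity competes more strongly at low partner”.

The flasks put winter ahead, with 99.5% for winter and 59.3% for autumn.

    starting material + free catalyst → free catalyst + open intermediate (k = 24.0 M⁻¹ s⁻¹)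
    free catalyst + open intermediate ⇌ catalyst intermediate (K = 1.00 M⁻¹, k = 13.0 M⁻¹ s⁻¹)
    coupling partner + catalyst intermediate → free catalyst + product (k = 2.00 M⁻¹ s⁻¹)
    coupling partner + protic impurity → quenched reagent (k = 0.0330 M⁻¹ s⁻¹)

The main reason for autumn's gap to winter is its smaller charge of coupling partner: with winter's equivalents, which raise its net partner to 1.67, autumn gives 98.5% instead of 59.3%. Left until 120 min, autumn as charged holds 66.7% product, at its cap of 66.7%, with 0% of its coupling partner left and 33.3% remaining as open intermediate. A further flask, like winter but with 0.38 M of starting material, has net partner 1.60, so its cap is full conversion, yet at 12.0 min it holds 36.5% product and 63.4% open intermediate.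

The earlier runs and the new flask are calculated on assumed constants; noise was put on by code.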